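## Retrosynthetic overview

Feature: in ring B (C4a, C5, C6, C7, C8, C8a) the only stereocentre, C7, is a tertiary α-ketol carbon (O, CH3) between C6=O and C8=O, and C8 sits on sp2 carbon C8a of pyran ring A. An acyl anion at C8 adding to a methyl ketone at C7 leaves exactly this pattern.
Disconnections, backwards: the orsellinate C7–O ester and the acid-labile groups; C7–C8 by an enantioselective carbene-catalysed aldehyde–ketone benzoin, which opens ring B to a 5-formyl-4-(2,3-dioxobutylidene)-4H-pyran; C8–C8a by reductive carbonylation of an enol triflate; C4a=C5 by sulfide contraction of a pyran-4-thione; the C3 side chain by oxidation–Wittig.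
Ring order: ring A is bought as kojic acid (5-OH becomes the handle for C8, CH2OH the acrylate, C4=O the C4a=C5 bond), ring B closes in the key step, and the arene arrives with orsellinic acid.
The C5 nucleophile is tethered through sulfur so that it can only reach C4a of a pyrylium stage whose α-position C1 is free, and C8 enters after the sulfur chemistry so that no aldehyde protection is needed.

Key step: step 8

Numbering: the isochromene numbering of the target is used for all intermediates (ring A: C1, O2, C3, C4, C4a, C8a).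

Assumption on the sense of induction: the (5aS,10bR) triazolium salt is taken to give 7S. This must be checked on the first run, and the equally available (5aR,10bS) salt is used if the sense is opposite.

Assumption on geometry: the 4-ylidene-4H-pyrans are drawn as the 4Z isomers (C6 syn to C8a), the only geometry that can cyclise. C4a=C5 is a push–pull (pyrylium-enolate) double bond, so E and Z forms are expected to interconvert under the acidic and basic conditions used, and either isomer or a mixture is carried on.

## Route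

Step 1
Reactants: 1 kojic acid (5-hydroxy-2-(hydroxymethyl)-4H-pyran-4-one)
Product: 2 6-(hydroxymethyl)-4-oxo-4H-pyran-3-yl trifluoromethanesulfonate
Conditions: PhNTf2 (1.05 equiv), Et3N (1.2 equiv), CH2Cl2/DMF, 0 → 23 °C
Reagents that add atoms: N-phenylbis(trifluoromethanesulfonimide), O=S(=O)(N(c1ccccc1)S(=O)(=O)C(F)(F)F)C(F)(F)F
Why: Selective O-sulfonylation, because only the acidic enolic 5-OH is ionised by Et3N and the mild triflyl donor leaves the neutral primary alcohol alone, so the handle for C8 is installed without a protecting group.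

Step 2
Reactants: 2 6-(hydroxymethyl)-4-oxo-4H-pyran-3-yl trifluoromethanesulfonate; 3 tert-butyl (triphenylphosphoranylidene)acetate
Product: 5 tert-butyl (E)-3-[4-oxo-5-(trifluoromethylsulfonyloxy)-4H-pyran-2-yl]prop-2-enoate, via 6-formyl-4-oxo-4H-pyran-3-yl triflate 4 (not isolated)
Conditions: MnO2 (10 equiv), 3 (1.2 equiv), CH2Cl2, 23 → 40 °C
Reagents that add atoms: none
Why: Tandem oxidation–Wittig olefination, in which MnO2 oxidises the allylic-type CH2OH and the stabilised ylide traps the hydrate-prone aldehyde at once as the E-enoate, while the enol triflate is inert to both reagents.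

Step 3
Reactants: 5 tert-butyl (E)-3-[4-oxo-5-(trifluoromethylsulfonyloxy)-4H-pyran-2-yl]prop-2-enoate
Product: 6 tert-butyl (E)-3-[4-thioxo-5-(trifluoromethylsulfonyloxy)-4H-pyran-2-yl]prop-2-enoate
Conditions: Lawesson's reagent (0.6 equiv), toluene, 80 °C
Reagents that add atoms: Lawesson's reagent, COc1ccc(cc1)P1(=S)SP(=S)(S1)c1ccc(OC)cc1
Why: Thionation with Lawesson's reagent, since the polarised vinylogous-ester carbonyl of a 4-pyranone reacts through the thiaoxaphosphetane much faster than the tert-butyl ester, and the triflate is a spectator.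

Step 4
Reactants: 7 3,3-dimethoxybutan-2-one
Product: 9 1-bromo-3,3-dimethoxybutan-2-one, via trimethylsilyl enol ether 8 (not isolated)
Conditions: LiN(SiMe3)2 (1.1 equiv), Me3SiCl (1.2 equiv), THF, −78 °C; then NBS (1.05 equiv), −78 → 0 °C
Reagents that add atoms: N-bromosuccinimide, O=C1CCC(=O)N1Br; chlorotrimethylsilane, C[Si](C)(C)Cl (silyl group of 8 only)
Why: α-Bromination through the silyl enol ether, because the ketone can enolise only toward its methyl group and NBS brominates under non-acidic conditions that leave the dimethyl ketal intact.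

Step 5
Reactants: 6 tert-butyl (E)-3-[4-thioxo-5-(trifluoromethylsulfonyloxy)-4H-pyran-2-yl]prop-2-enoate; 9 1-bromo-3,3-dimethoxybutan-2-one
Product: 12 tert-butyl (E)-3-[(4Z)-4-(3,3-dimethoxy-2-oxobutylidene)-5-(trifluoromethylsulfonyloxy)-4H-pyran-2-yl]prop-2-enoate, via 4-alkylthiopyrylium bromide 10 (not isolated), via spiro-thiirane 11 (not isolated)
Conditions: 9 (1.2 equiv), MeCN, 23 → 40 °C; then PPh3 (1.5 equiv), Et3N (1.5 equiv), 0 → 23 °C
Reagents that add atoms: none
Why: Eschenmoser sulfide contraction, in which soft S-alkylation of the thione gives the aromatic 4-alkylthiopyrylium salt, Et3N deprotonates the S–CH2–C=O unit, the tethered carbanion can close only on C4a (three-membered closure, so the free α-position C1 is not attacked) and PPh3 takes sulfur from the thiirane to leave C4a=C5.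

Step 6
Reactants: 12 tert-butyl (E)-3-[(4Z)-4-(3,3-dimethoxy-2-oxobutylidene)-5-(trifluoromethylsulfonyloxy)-4H-pyran-2-yl]prop-2-enoate
Product: 13 tert-butyl (E)-3-[(4Z)-4-(3,3-dimethoxy-2-oxobutylidene)-5-formyl-4H-pyran-2-yl]prop-2-enoate
Conditions: Pd(OAc)2 (5 mol %), dppp (5 mol %), CO (1 atm), Et3SiH (2 equiv, slow addition), Et3N (2.5 equiv), DMF, 65 °C
Reagents that add atoms: carbon monoxide, [C-]#[O+]
Why: Palladium-catalysed reductive carbonylation (formylation) of an enol triflate, in which zerovalent palladium inserts into C8a–OTf, CO inserts and the silane transfers hydride, so C8 arrives at the aldehyde level after the sulfur chemistry that a free aldehyde would not survive.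

Step 7
Reactants: 13 tert-butyl (E)-3-[(4Z)-4-(3,3-dimethoxy-2-oxobutylidene)-5-formyl-4H-pyran-2-yl]prop-2-enoate
Product: 14 tert-butyl (E)-3-[(4Z)-4-(2,3-dioxobutylidene)-5-formyl-4H-pyran-2-yl]prop-2-enoate
Conditions: 1 M aq. HCl, THF, 23 °C; azeotropic drying (toluene), used directly
Reagents that add atoms: water, O
Why: Acid-catalysed ketal hydrolysis, which should be easy because the donor-substituted C6 carbonyl hardly retards oxocarbenium formation at C7, while dilute acid at room temperature spares the tert-butyl ester and the acceptor-substituted 4H-pyran is acid-stable like ring A of the azaphilones.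

Step 8
Reactants: 14 tert-butyl (E)-3-[(4Z)-4-(2,3-dioxobutylidene)-5-formyl-4H-pyran-2-yl]prop-2-enoate
Product: 15 tert-butyl (E)-3-[(7S)-7-hydroxy-7-methyl-6,8-dioxo-7,8-dihydro-6H-isochromen-3-yl]prop-2-enoate
Conditions: (5aS,10bR)-2-(pentafluorophenyl)-5a,10b-dihydro-4H,6H-indeno[2,1-b][1,2,4]triazolo[4,3-d][1,4]oxazin-2-ium tetrafluoroborate (15 mol %), Et3N (15 mol %), 4 Å molecular sieves, THF (0.02 M), 23 °C, Ar
Reagents that add atoms: none
Why: Et3N deprotonates the triazolium salt, the carbene adds to the C8 aldehyde, proton transfer gives the enaminol (Breslow intermediate), its C8 attacks the C7 ketone, and collapse of the adduct releases the carbene and the C8 ketone. The closest known reaction type is the enantioselective intramolecular crossed aldehyde–ketone benzoin that gives six-membered tertiary α-ketols with aminoindanol-derived triazolium salts. Ring B closes 6-exo-trig through the new C7–C8 bond. C7 is set by the catalyst, whose indane wall blocks one face of the enaminol while the enol O–H···O=C7 hydrogen bond fixes which ketone face is presented, so the choice of catalyst enantiomer decides 7S. Attack at C7 rather than C6 follows because C6 is a push–pull, pyrylium-enolate-like carbonyl whose attack would also need a strained five-membered ring, whereas C7 is an activated α-dicarbonyl ketone; acyl-anion rather than homoenolate reactivity is favoured by the electron-poor N-C6F5 carbene and by O2 on C1. Only the 4Z isomer can close and rotation about the polarised C4a=C5 bond feeds it from the E isomer, the aldehyde has no α-hydrogen, and the weak base in catalytic amount together with dilution holds back enolisation of the C7 acetyl group (seven-membered aldol onto C8) and intermolecular benzoin.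

Step 9
Reactants: 16 orsellinic acid (2,4-dihydroxy-6-methylbenzoic acid)
Product: 17 methoxymethyl 2,4-bis(methoxymethoxy)-6-methylbenzoate
Conditions: MOMCl (3.6 equiv), i-Pr2NEt (4 equiv), DMF, 0 → 23 °C
Reagents that add atoms: chloromethyl methyl ether, COCCl
Why: Exhaustive O-alkylation (Williamson type) of the carboxylate and both phenols with the highly reactive α-chloro ether, run at or below room temperature so that the acid does not decarboxylate.

Step 10
Reactants: 17 methoxymethyl 2,4-bis(methoxymethoxy)-6-methylbenzoate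
Product: 18 2,4-bis(methoxymethoxy)-6-methylbenzoic acid
Conditions: LiOH (2 equiv), THF/H2O, 23 °C; then 1 M HCl to pH 4, 0 °C
Reagents that add atoms: lithium hydroxide, [Li+].[OH-] (oxygen of the acid OH)
Why: Saponification, since the acetal-type MOM ester is cleaved by hydroxide far more easily than a hindered alkyl orsellinate while the aryl MOM ethers are stable to base and to brief cold acidification.

Step 11
Reactants: 18 2,4-bis(methoxymethoxy)-6-methylbenzoic acid; 15 tert-butyl (E)-3-[(7S)-7-hydroxy-7-methyl-6,8-dioxo-7,8-dihydro-6H-isochromen-3-yl]prop-2-enoate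
Product: 20 (7S)-3-[(E)-3-tert-butoxy-3-oxoprop-1-enyl]-7-methyl-6,8-dioxo-7,8-dihydro-6H-isochromen-7-yl 2,4-bis(methoxymethoxy)-6-methylbenzoate, via aroyl chloride 19 (not isolated)
Conditions: 18 (1.5 equiv), 1-chloro-N,N,2-trimethylprop-1-en-1-amine (1.6 equiv), CH2Cl2, 0 °C; then 15, Et3N (3 equiv), DMAP (0.5 equiv), CH2Cl2, 0 → 23 °C
Reagents that add atoms: 1-chloro-N,N,2-trimethylprop-1-en-1-amine, CC(C)=C(Cl)N(C)C (chlorine of 19 only)
Why: Acid chloride formation with an α-chloroenamine under neutral conditions (no HCl, so the MOM ethers stay) followed by DMAP-catalysed acylation of the tertiary but acidic C7–OH, the esterification type used for 7-O-acyl azaphilones, which breaks no bond at C7 and so keeps 7S.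

Step 12
Reactants: 20 (7S)-3-[(E)-3-tert-butoxy-3-oxoprop-1-enyl]-7-methyl-6,8-dioxo-7,8-dihydro-6H-isochromen-7-yl 2,4-bis(methoxymethoxy)-6-methylbenzoate
Product: 21 (S)-mitorubrinic acid
Conditions: TFA/CH2Cl2 (1:2), H2O (5 equiv), 0 → 23 °C
Reagents that add atoms: none
Why: Global acidolysis, in which TFA ionises the tert-butyl ester (loss of isobutene) and hydrolyses both aryl MOM acetals, while the C7 aryl ester, ring A and the quaternary C7 are inert to acid.

## Compound list

| No. | Name | SMILES | Role |
|---|---|---|---|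
| 1 | kojic acid | OCC1=CC(=O)C(O)=CO1 | starting material |
| 2 | 6-(hydroxymethyl)-4-oxo-4H-pyran-3-yl trifluoromethanesulfonate | OCC1=CC(=O)C(OS(=O)(=O)C(F)(F)F)=CO1 | intermediate |
| 3 | tert-butyl (triphenylphosphoranylidene)acetate | CC(C)(C)OC(=O)C=P(c1ccccc1)(c1ccccc1)c1ccccc1 | starting material |
| 4 | 6-formyl-4-oxo-4H-pyran-3-yl trifluoromethanesulfonate | O=CC1=CC(=O)C(OS(=O)(=O)C(F)(F)F)=CO1 | intermediate |
| 5 | tert-butyl (E)-3-[4-oxo-5-(trifluoromethylsulfonyloxy)-4H-pyran-2-yl]prop-2-enoate | CC(C)(C)OC(=O)/C=C/C1=CC(=O)C(OS(=O)(=O)C(F)(F)F)=CO1 | intermediate |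
| 6 | tert-butyl (E)-3-[4-thioxo-5-(trifluoromethylsulfonyloxy)-4H-pyran-2-yl]prop-2-enoate | CC(C)(C)OC(=O)/C=C/C1=CC(=S)C(OS(=O)(=O)C(F)(F)F)=CO1 | intermediate |
| 7 | 3,3-dimethoxybutan-2-one | CC(=O)C(C)(OC)OC | starting material |
| 8 | (3,3-dimethoxybut-1-en-2-yl)oxy-trimethylsilane | C=C(O[Si](C)(C)C)C(C)(OC)OC | intermediate |
| 9 | 1-bromo-3,3-dimethoxybutan-2-one | BrCC(=O)C(C)(OC)OC | intermediate |
| 10 | 2-[(E)-3-tert-butoxy-3-oxoprop-1-enyl]-4-[(3,3-dimethoxy-2-oxobutyl)sulfanyl]-5-(trifluoromethylsulfonyloxy)pyrylium bromide | CC(OC)(OC)C(=O)CSc1cc(/C=C/C(=O)OC(C)(C)C)[o+]cc1OS(=O)(=O)C(F)(F)F.[Br-] | intermediate |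
| 11 | tert-butyl (E)-3-[2-(2,2-dimethoxypropanoyl)-8-(trifluoromethylsulfonyloxy)-6-oxa-1-thiaspiro[2.5]octa-4,7-dien-5-yl]prop-2-enoate (stereoisomer mixture at the thiirane) | CC(OC)(OC)C(=O)C1SC12C=C(/C=C/C(=O)OC(C)(C)C)OC=C2OS(=O)(=O)C(F)(F)F | intermediate |
| 12 | tert-butyl (E)-3-[(4Z)-4-(3,3-dimethoxy-2-oxobutylidene)-5-(trifluoromethylsulfonyloxy)-4H-pyran-2-yl]prop-2-enoate | CC(OC)(OC)C(=O)/C=C1/C=C(/C=C/C(=O)OC(C)(C)C)OC=C1OS(=O)(=O)C(F)(F)F | intermediate |
| 13 | tert-butyl (E)-3-[(4Z)-4-(3,3-dimethoxy-2-oxobutylidene)-5-formyl-4H-pyran-2-yl]prop-2-enoate | CC(OC)(OC)C(=O)/C=C1/C=C(/C=C/C(=O)OC(C)(C)C)OC=C1C=O | intermediate |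
| 14 | tert-butyl (E)-3-[(4Z)-4-(2,3-dioxobutylidene)-5-formyl-4H-pyran-2-yl]prop-2-enoate | CC(=O)C(=O)/C=C1/C=C(/C=C/C(=O)OC(C)(C)C)OC=C1C=O | intermediate |
| 15 | tert-butyl (E)-3-[(7S)-7-hydroxy-7-methyl-6,8-dioxo-7,8-dihydro-6H-isochromen-3-yl]prop-2-enoate | O[C@@]1(C)C(=O)C=C2C=C(/C=C/C(=O)OC(C)(C)C)OC=C2C1=O | intermediate |
| 16 | orsellinic acid | Cc1cc(O)cc(O)c1C(=O)O | starting material |
| 17 | methoxymethyl 2,4-bis(methoxymethoxy)-6-methylbenzoate | COCOC(=O)c1c(C)cc(OCOC)cc1OCOC | intermediate |
| 18 | 2,4-bis(methoxymethoxy)-6-methylbenzoic acid | Cc1cc(OCOC)cc(OCOC)c1C(=O)O | intermediate |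
| 19 | 2,4-bis(methoxymethoxy)-6-methylbenzoyl chloride | Cc1cc(OCOC)cc(OCOC)c1C(=O)Cl | intermediate |
| 20 | (7S)-3-[(E)-3-tert-butoxy-3-oxoprop-1-enyl]-7-methyl-6,8-dioxo-7,8-dihydro-6H-isochromen-7-yl 2,4-bis(methoxymethoxy)-6-methylbenzoate | Cc1cc(OCOC)cc(OCOC)c1C(=O)O[C@@]1(C)C(=O)C=C2C=C(/C=C/C(=O)OC(C)(C)C)OC=C2C1=O | intermediate |
| 21 | (S)-mitorubrinic acid, (E)-3-[(7S)-7-(2,4-dihydroxy-6-methylbenzoyl)oxy-7-methyl-6,8-dioxo-7,8-dihydro-6H-isochromen-3-yl]prop-2-enoic acid | Cc1cc(O)cc(O)c1C(=O)O[C@@]1(C)C(=O)C=C2C=C(/C=C/C(=O)O)OC=C2C1=O | target |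

## Step count and risks

Total step count: 12.
Longest linear sequence: 9 steps (1, 2, 3, 5, 6, 7, 8, 11, 12) from kojic acid.

**Step 8.** The acceptor is a small, flat α-diketone, so the chiral carbene may discriminate poorly between the two faces of the C7 carbonyl. Enantiopurity may also erode through retro-benzoin during a slow reaction of the donor-substituted aldehyde. The fallback moves stereocontrol from catalysis to resolution.
- It sets out from 14.
- Ring B is closed with the smaller achiral salt 2-(pentafluorophenyl)-6,7-dihydro-5H-pyrrolo[2,1-c][1,2,4]triazol-2-ium tetrafluoroborate and Et3N in THF. This gives racemic tert-butyl (E)-3-(7-hydroxy-7-methyl-6,8-dioxo-7,8-dihydro-6H-isochromen-3-yl)prop-2-enoate F1.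
- F1 is separated by preparative chromatography on a polysaccharide-based chiral stationary phase into 15 and the (7R)-ketol F2.
- The route is rejoined at 15.

**Step 5.** S-alkylation of the acceptor-substituted thione may be slow and reversible through dealkylation by bromide. Et3N or PPh3 may also add to the free α-position C1 of the pyrylium stage and open ring A before the carbanion closes on C4a. The fallback avoids the pyrylium salt and the base by a neutral carbenoid coupling of the thione with a diazoketone.
- It sets out from 7 and 6.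
- Compound 7 is trifluoroacetylated (LiN(SiMe3)2, CF3CO2CH2CF3, THF, −78 °C) to 1,1,1-trifluoro-5,5-dimethoxyhexane-2,4-dione F3.
- Detrifluoroacetylative diazo transfer (MsN3, Et3N, H2O, MeCN) gives 1-diazo-3,3-dimethoxybutan-2-one F4.
- Slow addition of F4 to 6 and Rh2(OAc)4 (1 mol %) in CH2Cl2 at 40 °C should give the thiocarbonyl ylide, which closes to thiirane 11.
- PPh3 then removes sulfur, so the route is rejoined at 11 and thereby at 12.

**Step 6.** Hydride may be transferred to the vinylpalladium species before CO is taken up, which loses the triflate without carbonylation. The palladium hydride–silane couple may also cause conjugate reduction of the dienone or the enoate. The fallback brings C8 in at the alcohol level by cross-coupling and adjusts the oxidation state afterwards.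
- It sets out from 12.
- Stille coupling with (tributylstannyl)methanol (Pd2(dba)3, P(2-furyl)3, LiCl, NMP, 55 °C) gives tert-butyl (E)-3-[(4Z)-4-(3,3-dimethoxy-2-oxobutylidene)-5-(hydroxymethyl)-4H-pyran-2-yl]prop-2-enoate F5.
- MnO2 in CH2Cl2 oxidises the allylic alcohol of F5.
- The route is rejoined at 13.

## Further compounds

F1 | step 8 | racemic tert-butyl (E)-3-(7-hydroxy-7-methyl-6,8-dioxo-7,8-dihydro-6H-isochromen-3-yl)prop-2-enoate | OC1(C)C(=O)C=C2C=C(/C=C/C(=O)OC(C)(C)C)OC=C2C1=O
F2 | step 8 | tert-butyl (E)-3-[(7R)-7-hydroxy-7-methyl-6,8-dioxo-7,8-dihydro-6H-isochromen-3-yl]prop-2-enoate | O[C@]1(C)C(=O)C=C2C=C(/C=C/C(=O)OC(C)(C)C)OC=C2C1=O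
F3 | step 5 | 1,1,1-trifluoro-5,5-dimethoxyhexane-2,4-dione | CC(OC)(OC)C(=O)CC(=O)C(F)(F)F
F4 | step 5 | 1-diazo-3,3-dimethoxybutan-2-one | CC(OC)(OC)C(=O)C=[N+]=[N-]
F5 | step 6 | tert-butyl (E)-3-[(4Z)-4-(3,3-dimethoxy-2-oxobutylidene)-5-(hydroxymethyl)-4H-pyran-2-yl]prop-2-enoate | CC(OC)(OC)C(=O)/C=C1/C=C(/C=C/C(=O)OC(C)(C)C)OC=C1CO
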